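The route cuts ring A, the 7-oxabicyclo[2.2.1]heptane, at C3–O, C3–C4 and C5–C6. In one operation a chiral dirhodium carboxylate converts an acyclic diazo diketone into a five-membered carbonyl ylide (O, C3, C2, C1, C6). The ylide adds benzyl methacrylate, which closes both rings and sets C3, C5 and C6. The step exploits the oxygen bridge between C3 and C6 of ring A, where C6 sits between the gem-dimethyl carbon C1 and the quaternary carbinol carbon C5. The precursor is a 2,2-dimethyl-1,3-diketone with a diazomethyl end (C3) and a silyloxymethyl end (C7). A C5 radical later turns the ester into the exo hydroxyl. Wittig couplings then join ring A to a triol aldehyde made from actinol.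

Key step: step 5

Assumption: carotenoid numbering is used (ring A C1–C6, chain C7–C15, primed numbers for the ring B half). Read this way, the target is (3R,5R,6S,3'R,5'S,6'S), with the C5 hydroxyl exo (syn to the oxygen bridge).
Assumption: the sense of induction of Rh2(PTTL)4 on this ylide cannot be predicted. The route uses the enantiomer of this catalyst that gives the configuration drawn.
Assumption: the cycloadduct and the three compounds derived from it before the radical step are drawn as the exo-ester epimer. An endo-ester epimer would be carried along and converges in step 7.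
Assumption: (4R,6R)-actinol and the C10 dialdehyde are taken as purchasable fine chemicals.

Step 1
Reactants: 1 methyl glycolate
Product: 2 methyl 2-[(triisopropylsilyl)oxy]acetate
Conditions: TIPSCl, imidazole, DMF, rt
Reagents that add atoms: chlorotriisopropylsilane (TIPSCl), CC(C)[Si](Cl)(C(C)C)C(C)C
Why: Silyl ether protection of a primary alcohol; the bulky, weakly basic TIPS-bound oxygen is chosen so that it should not compete with the C6 ketone for the carbenoid in step 5.

Step 2
Reactants: 3 benzyl isobutyrate; 2 methyl 2-[(triisopropylsilyl)oxy]acetate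
Product: 5 benzyl 2,2-dimethyl-3-oxo-4-[(triisopropylsilyl)oxy]butanoate, via lithium enolate 4 (not isolated)
Conditions: 3 (2.1 equiv), LDA (2.1 equiv), THF, −78 °C; then 2, −78 to −40 °C; AcOH quench at −78 °C
Reagents that add atoms: none
Why: Crossed Claisen condensation of a preformed, fully substituted lithium ester enolate with an activated α-alkoxy ester; the second equivalent of enolate should hold 5 as its C7 enolate until the cold quench, which shuts off retro-Claisen cleavage and double addition.

Step 3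
Reactants: 5 benzyl 2,2-dimethyl-3-oxo-4-[(triisopropylsilyl)oxy]butanoate
Product: 6 2,2-dimethyl-3-oxo-4-[(triisopropylsilyl)oxy]butanoic acid
Conditions: H2 (1 atm), Pd/C, EtOAc, rt; filtered, concentrated below 20 °C, used at once
Reagents that add atoms: none
Why: Catalytic hydrogenolysis of the benzyl ester frees the β-keto acid under neutral conditions, whereas hydroxide would attack this non-enolisable 1,3-dicarbonyl unit in a retro-Claisen sense; cold handling limits decarboxylation.

Step 4
Reactants: 6 2,2-dimethyl-3-oxo-4-[(triisopropylsilyl)oxy]butanoic acid; 7 (trimethylsilyl)diazomethane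
Product: 10 5-diazo-3,3-dimethyl-1-[(triisopropylsilyl)oxy]pentane-2,4-dione, via acid chloride 8 (not isolated), via silyl diazo ketone 9 (not isolated)
Conditions: 1-chloro-N,N,2-trimethylprop-1-en-1-amine, CH2Cl2, 0 °C; then 7 (2 equiv), Et3N, MeCN/THF, 0 °C; aq. NaHCO3 work-up
Reagents that add atoms: none
Why: Neutral acid chloride formation with an α-chloroenamine followed by acylation of the diazoalkane (first stage of the Arndt–Eistert sequence), the C-silyl group of 9 being lost to water on work-up; 8 has no α-hydrogen, so Et3N cannot make a ketene.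

Step 5
Reactants: 10 5-diazo-3,3-dimethyl-1-[(triisopropylsilyl)oxy]pentane-2,4-dione; 11 benzyl methacrylate
Product: 13 benzyl (1S,2R,4S)-2,6,6-trimethyl-5-oxo-1-{[(triisopropylsilyl)oxy]methyl}-7-oxabicyclo[2.2.1]heptane-2-carboxylate (ester exo), via carbonyl ylide 12 (not isolated)
Conditions: Rh2(PTTL)4 (1 mol %, whichever enantiomer gives the (1S,4S) adduct), 11 (5 equiv), PhCF3, 0 °C, 10 added slowly by syringe pump
Reagents that add atoms: none
Why: Loss of N2 gives a carbenoid of divalent rhodium at C3; the C6 ketone oxygen attacks it and closes the five-membered ring O–C3–C2–C1–C6 (Rh–C bond outside the ring, C6=O bond inside it), and ylide 12 then adds 11 in a concerted suprafacial [3+2] step that closes the second ring by forming C3–C4 and C5–C6. The closest known reaction type is the dirhodium-catalysed tandem ylide formation and cycloaddition of 2,2-disubstituted 1-diazo-2,4-diones with enones, together with its enantioselective form using phthalimido amino acid dirhodium catalysts. The step needs regioselectivity, and the substrate supplies it: C3, next to the C2 ketone, is the enolate-like end and bonds to the acrylate CH2, while C6 is the oxocarbenium-like end and bonds to the ester-bearing carbon. C3 and C6 are forced cis by the oxygen bridge, and their absolute sense depends on the chiral carboxylate wall staying on the ylide during the addition, which is the extrapolated part. C5 is set by exo or endo approach of the ester, and either outcome is acceptable because step 7 erases and resets this centre. Chemoselectivity is secured by the gem-dimethyl group (no enolisation, compressed chain), by the bulky TIPS ether (no oxonium ylide) and by slow addition into excess 11 (little ylide dimer or proton shift from C7).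

Step 6
Reactants: 13 benzyl ester cycloadduct
Product: 14 (1S,2R,4S)-2,6,6-trimethyl-5-oxo-1-{[(triisopropylsilyl)oxy]methyl}-7-oxabicyclo[2.2.1]heptane-2-carboxylic acid
Conditions: H2 (1 atm), Pd/C, EtOAc, rt
Reagents that add atoms: none
Why: Benzyl ester hydrogenolysis frees a carboxyl group that lies between two quaternary carbons without any attack at its shielded carbonyl; no stereocentre is touched.

Step 7
Reactants: 14 keto acid
Product: 18 (1S,4R,5R)-5-hydroxy-3,3,5-trimethyl-4-{[(triisopropylsilyl)oxy]methyl}-7-oxabicyclo[2.2.1]heptan-2-one (hydroxyl exo), via acid chloride 15 (not isolated), via thiohydroxamate ester 16 (not isolated), via hydroperoxide 17 (not isolated)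
Conditions: 1-chloro-N,N,2-trimethylprop-1-en-1-amine, CH2Cl2, 0 °C; sodium pyridine-2-thiolate 1-oxide, DMAP (cat.), toluene, dark, rt; O2 stream, t-BuSH, tungsten lamp, 0–10 °C; then P(OMe)3
Reagents that add atoms: dioxygen, O=O
Why: Barton decarboxylative hydroxylation; the tertiary C5 radical should take up O2 on the exo face because the endo face is covered by the endo methyl group on C1, so C5–OH ends up syn to the bridge whichever C5 epimer of 14 enters, and the phosphite reduces hydroperoxide 17.

Step 8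
Reactants: 18 hydroxy ketone
Product: 19 (1S,2S,4R,5R)-3,3,5-trimethyl-4-{[(triisopropylsilyl)oxy]methyl}-7-oxabicyclo[2.2.1]heptane-2,5-diol (C2 hydroxyl endo)
Conditions: NaBH4, MeOH, 0 °C
Reagents that add atoms: none
Why: Borohydride reduction of a strained α-alkoxy ketone; hydride should arrive from the open exo face and give the endo C2 alcohol, a centre that is removed again in step 10.

Step 9
Reactants: 19 diol
Product: 20 O-[(1S,2S,4R,5R)-5-hydroxy-3,3,5-trimethyl-4-{[(triisopropylsilyl)oxy]methyl}-7-oxabicyclo[2.2.1]heptan-2-yl] 1H-imidazole-1-carbothioate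
Conditions: 1,1'-thiocarbonyldiimidazole, DMAP, 1,2-dichloroethane, reflux
Reagents that add atoms: 1,1'-thiocarbonyldiimidazole, S=C(n1ccnc1)n1ccnc1
Why: Thioacylation for the Barton–McCombie reaction; only the secondary C2 hydroxyl should react, since the tertiary C5 hydroxyl is too hindered for this acyl transfer.

Step 10
Reactants: 20 imidazole thiocarbamate
Product: 21 (1R,2R,4R)-2,6,6-trimethyl-1-{[(triisopropylsilyl)oxy]methyl}-7-oxabicyclo[2.2.1]heptan-2-ol
Conditions: Bu3SnH, AIBN, toluene, 100 °C
Reagents that add atoms: none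
Why: Barton–McCombie deoxygenation; a radical method is chosen because anionic hydrazone-based deoxygenations could expel the C3–O bridge, whereas a secondary C2 radical does not cleave a β C–O bond before it takes hydrogen from the stannane.

Step 11
Reactants: 21 TIPS ether
Product: 22 (1R,2R,4R)-1-(hydroxymethyl)-2,6,6-trimethyl-7-oxabicyclo[2.2.1]heptan-2-ol
Conditions: TBAF, THF, rt
Reagents that add atoms: none
Why: Fluoride-induced cleavage of the silyl ether, to which the ether bridge and the tertiary alcohol are inert.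

Step 12
Reactants: 22 diol
Product: 23 (1S,2R,4R)-2-hydroxy-2,6,6-trimethyl-7-oxabicyclo[2.2.1]heptane-1-carbaldehyde
Conditions: Dess–Martin periodinane, CH2Cl2, rt
Reagents that add atoms: none
Why: Dess–Martin oxidation; only the primary alcohol can be oxidised, the bridgehead aldehyde has no α-hydrogen, and the base-free medium avoids retro-aldol cleavage.

Step 13
Reactants: 23 bridgehead aldehyde; 24 1-(triphenylphosphoranylidene)propan-2-one
Product: 25 (E)-4-[(1S,2R,4R)-2-hydroxy-2,6,6-trimethyl-7-oxabicyclo[2.2.1]heptan-1-yl]but-3-en-2-one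
Conditions: toluene, 90 °C
Reagents that add atoms: none
Why: Wittig olefination with a stabilised ylide, which is E-selective and needs no added base, so the β-hydroxy aldehyde never meets an alkoxide that could start retro-aldol cleavage of C5–C6.

Step 14
Reactants: 25 enone; 26 vinylmagnesium bromide
Product: 27 (E)-1-[(1S,2R,4R)-2-hydroxy-2,6,6-trimethyl-7-oxabicyclo[2.2.1]heptan-1-yl]-3-methylpenta-1,4-dien-3-ol (both C9 epimers)
Conditions: 26 (3 equiv), THF, −78 to −20 °C; aqueous work-up
Reagents that add atoms: none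
Why: 1,2-Addition of a Grignard reagent to an enone, as in the classical conversion of an ionone into a vinylionol; one equivalent is spent on the C5 hydroxyl, and the new C9 carbinol centre forms without control, which does not matter because it becomes sp2 in step 15.

Step 15
Reactants: 27 vinyl carbinol
Product: 28 {(2E,4E)-5-[(1S,2R,4R)-2-hydroxy-2,6,6-trimethyl-7-oxabicyclo[2.2.1]heptan-1-yl]-3-methylpenta-2,4-dienyl}triphenylphosphonium bromide
Conditions: PPh3·HBr, MeOH, rt
Reagents that add atoms: triphenylphosphine hydrobromide, Br.c1ccc(cc1)P(c1ccccc1)c1ccccc1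
Why: Acid-mediated allylic substitution with transposition (vinyl carbinol to phosphonium salt); the delocalised cation is captured irreversibly by the phosphine at the unhindered C11, and the more stable 9E salt should prevail and can be purified by crystallisation.

Step 16
Reactants: 28 C15 phosphonium bromide; 29 (2E,4E,6E)-2,7-dimethylocta-2,4,6-trienedial
Product: 31 (3R,5R,6S)-3,6-epoxy-5-hydroxy-5,6-dihydro-12'-apo-β-caroten-12'-al (all-E), via ylide 30 (not isolated)
Conditions: 29 (2 equiv), 1,2-epoxybutane, EtOH, reflux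
Reagents that add atoms: none
Why: Wittig reaction under base-free epoxide conditions (bromide opens the epoxide and the alkoxide so formed deprotonates 28); excess dialdehyde restricts the reaction to one formyl group, and the hot medium should equilibrate the new C11=C12 bond to E.

Step 17
Reactants: 31 C25 aldehyde
Product: 32 (3R,5R,6S)-3,6-epoxy-5,6-dihydro-12'-apo-β-carotene-5,12'-diol
Conditions: NaBH4, MeOH/CH2Cl2, 0 °C
Reagents that add atoms: none
Why: Chemoselective 1,2-reduction of a polyenal with borohydride.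

Step 18
Reactants: 32 C25 alcohol
Product: 33 [(3R,5R,6S)-3,6-epoxy-5-hydroxy-5,6-dihydro-12'-apo-β-caroten-12'-yl]triphenylphosphonium bromide
Conditions: PPh3·HBr, CH2Cl2/MeOH, rt
Reagents that add atoms: triphenylphosphine hydrobromide, Br.c1ccc(cc1)P(c1ccccc1)c1ccccc1
Why: Phosphonium salt formation from a primary polyenylic alcohol through its stabilised cation, the standard entry to carotenoid Wittig salts; the tertiary C5 hydroxyl is not allylic and should stay untouched.

Step 19
Reactants: 34 (4R,6R)-4-hydroxy-2,2,6-trimethylcyclohexanone (actinol)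
Product: 35 (1S,5R)-3,3,5-trimethyl-4-oxocyclohexyl 4-nitrobenzoate
Conditions: 4-nitrobenzoic acid, PPh3, DIAD, THF, 0 °C to rt
Reagents that add atoms: 4-nitrobenzoic acid, O=C(O)c1ccc(cc1)[N+](=O)[O-]
Why: Mitsunobu reaction; SN2 displacement of the activated axial hydroxyl inverts this carbon to the configuration needed for C3' and installs the protecting ester in the same operation, while the methyl-bearing centre of 34 is lost in step 20.

Step 20
Reactants: 35 keto ester
Product: 36 (S)-3,5,5-trimethyl-4-{[(trifluoromethyl)sulfonyl]oxy}cyclohex-3-en-1-yl 4-nitrobenzoate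
Conditions: Tf2O, 2,6-di-tert-butyl-4-methylpyridine, CH2Cl2, 0 °C to rt
Reagents that add atoms: trifluoromethanesulfonic anhydride, O=S(=O)(OS(=O)(=O)C(F)(F)F)C(F)(F)F
Why: Enol triflate formation by O-sulfonylation of the ketone and loss of its only α-hydrogen, so that a single, tetrasubstituted regioisomer can form; the non-nucleophilic base leaves the ester untouched.

Step 21
Reactants: 37 (E)-3-methylpent-2-en-4-yn-1-ol
Product: 38 (2E,4E)-3-methyl-5-(tributylstannyl)penta-2,4-dien-1-ol
Conditions: Bu3SnH, PdCl2(PPh3)2 (cat.), THF, 0 °C to rt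
Reagents that add atoms: tributyltin hydride, CCCC[SnH](CCCC)CCCC
Why: Palladium-catalysed syn hydrostannation of a terminal enyne places tin on the terminal carbon and gives the E-vinylstannane.

Step 22
Reactants: 38 stannyl dienol
Product: 39 (2E,4E)-3-methyl-5-(tributylstannyl)penta-2,4-dienal
Conditions: MnO2, CH2Cl2, rt
Reagents that add atoms: none
Why: Allylic alcohol oxidation with activated MnO2, which leaves the vinylstannane and both double-bond geometries intact.

Step 23
Reactants: 36 enol triflate; 39 stannyl dienal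
Product: 40 (S)-3,5,5-trimethyl-4-[(1E,3E)-3-methyl-5-oxopenta-1,3-dienyl]cyclohex-3-en-1-yl 4-nitrobenzoate
Conditions: Pd2(dba)3 (cat.), AsPh3, NMP, 50 °C
Reagents that add atoms: none
Why: Stille cross-coupling (zerovalent palladium with the weakly bound ligand AsPh3 in a polar solvent, conditions suited to hindered cyclohexenyl triflates) forms C6'–C7' with retention of the stannane geometry.

Step 24
Reactants: 40 trienal ester
Product: 41 (2E,4E)-5-[(4S)-4-hydroxy-2,6,6-trimethylcyclohex-1-enyl]-3-methylpenta-2,4-dienal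
Conditions: K2CO3 (cat.), MeOH, 0 °C
Reagents that add atoms: none
Why: Base-catalysed transesterification; the electron-poor benzoate is cleaved under conditions mild enough for the trienal, and C3' is not touched.

Step 25
Reactants: 41 hydroxy trienal
Product: 42 (2E,4E)-5-[(1S,4R,6R)-4-hydroxy-2,2,6-trimethyl-7-oxabicyclo[4.1.0]heptan-1-yl]-3-methylpenta-2,4-dienal
Conditions: VO(acac)2 (cat.), t-BuOOH (decane), toluene, 0 °C to rt
Reagents that add atoms: tert-butyl hydroperoxide, CC(C)(C)OO
Why: Hydroxyl-directed epoxidation of a homoallylic alcohol; the vanadium-bound peroxide is delivered to C5'=C6' on the face of the C3' hydroxyl (syn epoxide), and the other double bonds are electron-poor and out of reach.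

Step 26
Reactants: 42 syn epoxide
Product: 43 (2E,4E)-3-methyl-5-[(1S,2S,4R)-1,2,4-trihydroxy-2,6,6-trimethylcyclohexyl]penta-2,4-dienal
Conditions: aq. HClO4 (cat.), THF/H2O, 0 °C to rt
Reagents that add atoms: water, O
Why: Acid-catalysed trans-diaxial epoxide hydrolysis; the electron-poor dienal holds the C6'–O bond, so water should attack the tertiary C5' from the opposite face with inversion, which gives the 5',6'-trans diol with C6'–OH cis and C5'–OH trans to C3'–OH.

Step 27
Reactants: 33 C25 phosphonium bromide; 43 triol aldehyde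
Product: 45 (3R,5R,6S,3'R,5'S,6'S)-3,6-epoxy-5,6,5',6'-tetrahydro-β,β-carotene-5,3',5',6'-tetrol (CNP0261804.1), via ylide 44 (not isolated)
Conditions: 1,2-epoxybutane, EtOH, reflux, argon, dark; crystallisation
Reagents that add atoms: none
Why: Wittig reaction under base-free epoxide conditions tolerates the four free hydroxyl groups; the new C11'=C12' bond should equilibrate to E in the hot medium, the all-E tetrol can be purified by crystallisation, and no stereocentre is touched.

Compound list
1 | methyl glycolate | COC(=O)CO | starting material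
2 | methyl 2-[(triisopropylsilyl)oxy]acetate | COC(=O)CO[Si](C(C)C)(C(C)C)C(C)C | intermediate
3 | benzyl isobutyrate | CC(C)C(=O)OCc1ccccc1 | starting material
4 | lithium 1-(benzyloxy)-2-methylprop-1-en-1-olate | [Li+].CC(C)=C([O-])OCc1ccccc1 | intermediate
5 | benzyl 2,2-dimethyl-3-oxo-4-[(triisopropylsilyl)oxy]butanoate | CC(C)[Si](C(C)C)(C(C)C)OCC(=O)C(C)(C)C(=O)OCc1ccccc1 | intermediate
6 | 2,2-dimethyl-3-oxo-4-[(triisopropylsilyl)oxy]butanoic acid | CC(C)[Si](C(C)C)(C(C)C)OCC(=O)C(C)(C)C(=O)O | intermediate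
7 | (trimethylsilyl)diazomethane | C[Si](C)(C)C=[N+]=[N-] | starting material
8 | 2,2-dimethyl-3-oxo-4-[(triisopropylsilyl)oxy]butanoyl chloride | CC(C)[Si](C(C)C)(C(C)C)OCC(=O)C(C)(C)C(=O)Cl | intermediate
9 | 5-diazo-3,3-dimethyl-1-[(triisopropylsilyl)oxy]-5-(trimethylsilyl)pentane-2,4-dione | CC(C)[Si](C(C)C)(C(C)C)OCC(=O)C(C)(C)C(=O)C(=[N+]=[N-])[Si](C)(C)C | intermediate
10 | 5-diazo-3,3-dimethyl-1-[(triisopropylsilyl)oxy]pentane-2,4-dione | CC(C)[Si](C(C)C)(C(C)C)OCC(=O)C(C)(C)C(=O)C=[N+]=[N-] | intermediate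
11 | benzyl methacrylate | C=C(C)C(=O)OCc1ccccc1 | starting material
12 | carbonyl ylide, 4,4-dimethyl-3-oxo-5-{[(triisopropylsilyl)oxy]methyl}-3,4-dihydrofuran-1-ium-2-ide (rhodium-associated) | CC(C)[Si](C(C)C)(C(C)C)OCC1=[O+][CH-]C(=O)C1(C)C | intermediate
13 | benzyl (1S,2R,4S)-2,6,6-trimethyl-5-oxo-1-{[(triisopropylsilyl)oxy]methyl}-7-oxabicyclo[2.2.1]heptane-2-carboxylate (ester exo) | CC(C)[Si](C(C)C)(C(C)C)OC[C@]12O[C@H](C(=O)C1(C)C)C[C@@]2(C)C(=O)OCc1ccccc1 | intermediate
14 | (1S,2R,4S)-2,6,6-trimethyl-5-oxo-1-{[(triisopropylsilyl)oxy]methyl}-7-oxabicyclo[2.2.1]heptane-2-carboxylic acid | CC(C)[Si](C(C)C)(C(C)C)OC[C@]12O[C@H](C(=O)C1(C)C)C[C@@]2(C)C(=O)O | intermediate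
15 | acid chloride of 14 | CC(C)[Si](C(C)C)(C(C)C)OC[C@]12O[C@H](C(=O)C1(C)C)C[C@@]2(C)C(=O)Cl | intermediate
16 | 2-thioxopyridin-1(2H)-yl ester of 14 | CC(C)[Si](C(C)C)(C(C)C)OC[C@]12O[C@H](C(=O)C1(C)C)C[C@@]2(C)C(=O)ON1C=CC=CC1=S | intermediate
17 | (1S,4R,5R)-5-hydroperoxy-3,3,5-trimethyl-4-{[(triisopropylsilyl)oxy]methyl}-7-oxabicyclo[2.2.1]heptan-2-one (exo) | CC(C)[Si](C(C)C)(C(C)C)OC[C@]12O[C@H](C(=O)C1(C)C)C[C@@]2(C)OO | intermediate
18 | (1S,4R,5R)-5-hydroxy-3,3,5-trimethyl-4-{[(triisopropylsilyl)oxy]methyl}-7-oxabicyclo[2.2.1]heptan-2-one (hydroxyl exo) | CC(C)[Si](C(C)C)(C(C)C)OC[C@]12O[C@H](C(=O)C1(C)C)C[C@@]2(C)O | intermediate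
19 | (1S,2S,4R,5R)-3,3,5-trimethyl-4-{[(triisopropylsilyl)oxy]methyl}-7-oxabicyclo[2.2.1]heptane-2,5-diol | CC(C)[Si](C(C)C)(C(C)C)OC[C@]12O[C@H]([C@@H](O)C1(C)C)C[C@@]2(C)O | intermediate
20 | O-[(1S,2S,4R,5R)-5-hydroxy-3,3,5-trimethyl-4-{[(triisopropylsilyl)oxy]methyl}-7-oxabicyclo[2.2.1]heptan-2-yl] 1H-imidazole-1-carbothioate | CC(C)[Si](C(C)C)(C(C)C)OC[C@]12O[C@H]([C@@H](OC(=S)n3ccnc3)C1(C)C)C[C@@]2(C)O | intermediate
21 | (1R,2R,4R)-2,6,6-trimethyl-1-{[(triisopropylsilyl)oxy]methyl}-7-oxabicyclo[2.2.1]heptan-2-ol | CC(C)[Si](C(C)C)(C(C)C)OC[C@]12O[C@H](CC1(C)C)C[C@@]2(C)O | intermediate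
22 | (1R,2R,4R)-1-(hydroxymethyl)-2,6,6-trimethyl-7-oxabicyclo[2.2.1]heptan-2-ol | OC[C@]12O[C@H](CC1(C)C)C[C@@]2(C)O | intermediate
23 | (1S,2R,4R)-2-hydroxy-2,6,6-trimethyl-7-oxabicyclo[2.2.1]heptane-1-carbaldehyde | O=C[C@]12O[C@H](CC1(C)C)C[C@@]2(C)O | intermediate
24 | 1-(triphenylphosphoranylidene)propan-2-one | CC(=O)C=P(c1ccccc1)(c1ccccc1)c1ccccc1 | starting material
25 | (E)-4-[(1S,2R,4R)-2-hydroxy-2,6,6-trimethyl-7-oxabicyclo[2.2.1]heptan-1-yl]but-3-en-2-one | CC(=O)/C=C/[C@]12O[C@H](CC1(C)C)C[C@@]2(C)O | intermediate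
26 | vinylmagnesium bromide | C=C[Mg]Br | starting material
27 | (E)-1-[(1S,2R,4R)-2-hydroxy-2,6,6-trimethyl-7-oxabicyclo[2.2.1]heptan-1-yl]-3-methylpenta-1,4-dien-3-ol (both C9 epimers) | C=CC(C)(O)/C=C/[C@]12O[C@H](CC1(C)C)C[C@@]2(C)O | intermediate
28 | {(2E,4E)-5-[(1S,2R,4R)-2-hydroxy-2,6,6-trimethyl-7-oxabicyclo[2.2.1]heptan-1-yl]-3-methylpenta-2,4-dienyl}triphenylphosphonium bromide | CC(/C=C/[C@]12O[C@H](CC1(C)C)C[C@@]2(C)O)=C\C[P+](c1ccccc1)(c1ccccc1)c1ccccc1.[Br-] | intermediate
29 | (2E,4E,6E)-2,7-dimethylocta-2,4,6-trienedial | O=C/C(C)=C/C=C/C=C(C)/C=O | starting material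
30 | ylide of 28 | CC(/C=C/[C@]12O[C@H](CC1(C)C)C[C@@]2(C)O)=C\C=P(c1ccccc1)(c1ccccc1)c1ccccc1 | intermediate
31 | (3R,5R,6S)-3,6-epoxy-5-hydroxy-5,6-dihydro-12'-apo-β-caroten-12'-al | CC(/C=C/C=C(C)/C=C/[C@]12O[C@H](CC1(C)C)C[C@@]2(C)O)=C\C=C\C=C(C)\C=O | intermediate
32 | (3R,5R,6S)-3,6-epoxy-5,6-dihydro-12'-apo-β-carotene-5,12'-diol | CC(/C=C/C=C(C)/C=C/[C@]12O[C@H](CC1(C)C)C[C@@]2(C)O)=C\C=C\C=C(C)\CO | intermediate
33 | [(3R,5R,6S)-3,6-epoxy-5-hydroxy-5,6-dihydro-12'-apo-β-caroten-12'-yl]triphenylphosphonium bromide | CC(/C=C/C=C(C)/C=C/[C@]12O[C@H](CC1(C)C)C[C@@]2(C)O)=C\C=C\C=C(C)\C[P+](c1ccccc1)(c1ccccc1)c1ccccc1.[Br-] | intermediate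
34 | (4R,6R)-4-hydroxy-2,2,6-trimethylcyclohexanone (actinol) | O=C1C(C)(C)C[C@H](O)C[C@H]1C | starting material
35 | (1S,5R)-3,3,5-trimethyl-4-oxocyclohexyl 4-nitrobenzoate | O=C1C(C)(C)C[C@@H](OC(=O)c2ccc(cc2)[N+](=O)[O-])C[C@H]1C | intermediate
36 | (S)-3,5,5-trimethyl-4-{[(trifluoromethyl)sulfonyl]oxy}cyclohex-3-en-1-yl 4-nitrobenzoate | CC1=C(OS(=O)(=O)C(F)(F)F)C(C)(C)C[C@@H](OC(=O)c2ccc(cc2)[N+](=O)[O-])C1 | intermediate
37 | (E)-3-methylpent-2-en-4-yn-1-ol | OC/C=C(C)/C#C | starting material
38 | (2E,4E)-3-methyl-5-(tributylstannyl)penta-2,4-dien-1-ol | OC/C=C(C)/C=C/[Sn](CCCC)(CCCC)CCCC | intermediate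
39 | (2E,4E)-3-methyl-5-(tributylstannyl)penta-2,4-dienal | O=C/C=C(C)/C=C/[Sn](CCCC)(CCCC)CCCC | intermediate
40 | (S)-3,5,5-trimethyl-4-[(1E,3E)-3-methyl-5-oxopenta-1,3-dienyl]cyclohex-3-en-1-yl 4-nitrobenzoate | O=C/C=C(C)/C=C/C1=C(C)C[C@H](OC(=O)c2ccc(cc2)[N+](=O)[O-])CC1(C)C | intermediate
41 | (2E,4E)-5-[(4S)-4-hydroxy-2,6,6-trimethylcyclohex-1-enyl]-3-methylpenta-2,4-dienal | O=C/C=C(C)/C=C/C1=C(C)C[C@H](O)CC1(C)C | intermediate
42 | (2E,4E)-5-[(1S,4R,6R)-4-hydroxy-2,2,6-trimethyl-7-oxabicyclo[4.1.0]heptan-1-yl]-3-methylpenta-2,4-dienal | O=C/C=C(C)/C=C/[C@@]12O[C@]1(C)C[C@H](O)CC2(C)C | intermediate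
43 | (2E,4E)-3-methyl-5-[(1S,2S,4R)-1,2,4-trihydroxy-2,6,6-trimethylcyclohexyl]penta-2,4-dienal | O=C/C=C(C)/C=C/[C@]1(O)C(C)(C)C[C@@H](O)C[C@]1(C)O | intermediate
44 | ylide of 33 | CC(/C=C/C=C(C)/C=C/[C@]12O[C@H](CC1(C)C)C[C@@]2(C)O)=C\C=C\C=C(C)\C=P(c1ccccc1)(c1ccccc1)c1ccccc1 | intermediate
45 | (3R,5R,6S,3'R,5'S,6'S)-3,6-epoxy-5,6,5',6'-tetrahydro-β,β-carotene-5,3',5',6'-tetrol | CC(/C=C/C=C(C)/C=C/[C@]12O[C@H](CC1(C)C)C[C@@]2(C)O)=C\C=C\C=C(C)\C=C\C=C(C)\C=C\[C@]1(O)C(C)(C)C[C@@H](O)C[C@]1(C)O | target

Total step count: 27. Longest linear sequence: 19 (steps 1–18 and 27).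

Steps most likely to fail

Step 5. The ylide may leave rhodium before it meets the hindered alkene, so that facial selectivity is lost. The slow union of the two fully substituted carbons C5 and C6 also leaves time for a proton shift from C7 or for ylide dimerisation. The fallback replaces catalyst control by a separable, hydrogenolysable chiral ester. It sets out from 10 and comes back at 14.
- The dipolarophile becomes (S)-1-phenylethyl methacrylate F1, made from commercial (S)-1-phenylethanol and methacryloyl chloride (Et3N, CH2Cl2).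
- The cycloaddition is run with achiral Rh2(OAc)4 in neat F1.
- The two ring antipodes are now diastereomers. The one with the ring configuration of 13, (S)-1-phenylethyl (1S,2R,4S)-2,6,6-trimethyl-5-oxo-1-{[(triisopropylsilyl)oxy]methyl}-7-oxabicyclo[2.2.1]heptane-2-carboxylate F2, would be separated by chromatography or crystallisation.
- Hydrogenolysis of this benzylic ester (H2, Pd/C, EtOAc) gives 14.

Step 26. The positive charge developing at C5' may be discharged by proton loss, or by migration of C1' (ring contraction), faster than water is captured. Some water may also enter at C6'. The fallback brings the oxygen in as a peroxide under nearly neutral catalysis. It sets out from 42 and comes back at 43.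
- Perhydrolysis of 42 with ethereal H2O2 and catalytic H3PMo12O40 at rt is used, because the far more nucleophilic peroxide needs much less acid.
- This should give (2E,4E)-5-[(1S,2S,4R)-2-hydroperoxy-1,4-dihydroxy-2,6,6-trimethylcyclohexyl]-3-methylpenta-2,4-dienal F5 with the same inversion at C5'.
- PPh3 in THF at 0 °C then reduces the O–O bond to give 43.

Step 7. Acylation of the thiohydroxamate by the shielded acid chloride may be slower than decay of the light-sensitive ester. The thiol may also hand hydrogen to the C5 radical before oxygen is captured. The fallback makes a C–B bond first and uses a bench-stable active ester. It sets out from 14 through 15 and comes back at 18.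
- Acid chloride 15 with N-hydroxyphthalimide and Et3N (CH2Cl2, warmed if needed) gives the 1,3-dioxoisoindolin-2-yl ester of 14 F3.
- Photoinduced decarboxylative borylation (bis(catecholato)diboron, DMAc, blue light; then pinacol, Et3N) should place boron on the open exo face and give the exo C5 pinacol boronate F4.
- NaBO3 in THF/H2O oxidises the C–B bond with retention to give 18.

Further compounds
F1 | step 5 | (S)-1-phenylethyl methacrylate | C=C(C)C(=O)O[C@@H](C)c1ccccc1
F2 | step 5 | (S)-1-phenylethyl (1S,2R,4S)-2,6,6-trimethyl-5-oxo-1-{[(triisopropylsilyl)oxy]methyl}-7-oxabicyclo[2.2.1]heptane-2-carboxylate | CC(C)[Si](C(C)C)(C(C)C)OC[C@]12O[C@H](C(=O)C1(C)C)C[C@@]2(C)C(=O)O[C@@H](C)c1ccccc1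
F3 | step 7 | 1,3-dioxoisoindolin-2-yl ester of 14 | CC(C)[Si](C(C)C)(C(C)C)OC[C@]12O[C@H](C(=O)C1(C)C)C[C@@]2(C)C(=O)ON1C(=O)c2ccccc2C1=O
F4 | step 7 | exo C5 pinacol boronate, 3,3,5-trimethyl-5-(4,4,5,5-tetramethyl-1,3,2-dioxaborolan-2-yl)-4-{[(triisopropylsilyl)oxy]methyl}-7-oxabicyclo[2.2.1]heptan-2-one | CC(C)[Si](C(C)C)(C(C)C)OC[C@]12O[C@H](C(=O)C1(C)C)C[C@@]2(C)B1OC(C)(C)C(C)(C)O1
F5 | step 26 | (2E,4E)-5-[(1S,2S,4R)-2-hydroperoxy-1,4-dihydroxy-2,6,6-trimethylcyclohexyl]-3-methylpenta-2,4-dienal | O=C/C=C(C)/C=C/[C@]1(O)C(C)(C)C[C@@H](O)C[C@]1(C)OO
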